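**Plan**

1. Retrosynthesis: the C8 methylidene is cut to a ketone and the cyclopentene is cut at C2=C3 (azulene numbering). This bond lies between the two ring-fusion carbons (C3 with its methyl sits on C3a; C2 is joined through C1H2 to C8a), so it maps onto an isopropenyl group on C3a and an allyl group on C8a of a cycloheptanone whose carbonyl (C8) is α to C8a.
2. These two groups are cut back to a 4-alkoxycyclohept-2-enone (conjugate addition at C3a, enolate allylation at C8a); the seven-membered ring is cut at C3a=C8a (first metathesis) and the chain at C5–C6 into a lactone enolate (11) and a sugar-derived triflate (4).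
3. Forward: the side-chain lactone is alkylated, opened and extended to an acyclic dienone; the seven-membered ring arises first (step 12), the enone is transposed (steps 13–17), and the cyclopentene is closed last (step 19); the C8 ketone and the protecting groups are then exchanged for the methylidene and the acetates.
4. Stereochemistry: C2′/C3′ of the side chain from a syn-crotylboration; C5 from lactone alkylation anti to the methyl; C7 from D-erythronolactone; C4 from an oxazaborolidine reduction; C3a and C8a from cuprate addition anti to the C4 oxygen and allylation anti to the new isopropenyl group, which fixes the trans ring fusion before the ring is closed.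

Key step: step 19

Assumption: the sense of induction of the crotylborane and the transfer-hydrogenation catalyst is taken from the accepted transition-state models; for the oxazaborolidine, one calibration run settles the choice of enantiomer. Abbreviations in names: TBS = tert-butyldimethylsilyl, TIPS = triisopropylsilyl, PMB = 4-methoxybenzyl, R* = (2S,3S)-6-methyl-3-(TIPS-oxy)hept-5-en-2-yl; bicyclic products carry azulene numbering.

**Route**

Step 1
Reactants: 1 (3aR,6aR)-2,2-dimethyldihydrofuro[3,4-d][1,3]dioxol-4(3aH)-one (2,3-O-isopropylidene-D-erythronolactone)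
Product: 2 (3aR,6aR)-2,2-dimethyltetrahydrofuro[3,4-d][1,3]dioxol-4-ol (lactol, mixture of anomers)
Conditions: i-Bu2AlH, CH2Cl2, −78 °C; aq. Rochelle salt
Reagents that add atoms: none
Why: Partial reduction of a γ-lactone by a dialkylaluminium hydride at low temperature stops at the lactol because the tetrahedral aluminium hemiacetal does not collapse before work-up, and the two ring stereocenters are not touched.

Step 2
Reactants: 2 (3aR,6aR)-2,2-dimethyltetrahydrofuro[3,4-d][1,3]dioxol-4-ol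
Product: 3 [(4R,5S)-2,2-dimethyl-5-vinyl-1,3-dioxolan-4-yl]methanol
Conditions: Ph3PCH3Br, KOt-Bu, THF, 0 °C → rt
Reagents that add atoms: methyltriphenylphosphonium bromide, C[P+](c1ccccc1)(c1ccccc1)c1ccccc1.[Br-]
Why: Wittig methylenation of the hydroxy aldehyde in equilibrium with the lactol should give the vinyl dioxolane with both stereocenters of the cis-dioxolane carried over unchanged.

Step 3
Reactants: 3 [(4R,5S)-2,2-dimethyl-5-vinyl-1,3-dioxolan-4-yl]methanol
Product: 4 [(4R,5S)-2,2-dimethyl-5-vinyl-1,3-dioxolan-4-yl]methyl trifluoromethanesulfonate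
Conditions: Tf2O, pyridine, CH2Cl2, −78 → −20 °C; used at once
Reagents that add atoms: trifluoromethanesulfonic anhydride, O=S(=O)(OS(=O)(=O)C(F)(F)F)C(F)(F)F
Why: O-Sulfonylation of the primary alcohol gives the most reactive leaving group available, which is needed because the β-oxygen retards SN2 displacement at this carbon.

Step 4
Reactants: 5 4-methylpent-3-en-1-ol
Product: 6 4-methylpent-3-enal
Conditions: Dess–Martin periodinane, NaHCO3, CH2Cl2, 0 °C; used crude
Reagents that add atoms: none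
Why: Dess–Martin oxidation under buffered, non-basic conditions should give the β,γ-unsaturated aldehyde without migration of the double bond into conjugation.

Step 5
Reactants: 6 4-methylpent-3-enal
Product: 7 (3S,4S)-3,7-dimethylocta-1,6-dien-4-ol
Conditions: (Z)-crotyl-Ipc2B [cis-but-2-ene, n-BuLi, KOt-Bu, THF, −78 → −45 °C; (+)-Ipc2BOMe; BF3·OEt2], −78 °C; then NaOH, H2O2
Reagents that add atoms: cis-but-2-ene, C/C=C\C
Why: Brown crotylboration through a closed chair transition state turns the (Z)-crotyl geometry into the syn C3/C4 relationship, and the isopinocampheyl groups of the (+)-Ipc2BOMe-derived reagent should direct addition to the Re face of the aldehyde, which sets C4 and hence C3 as S.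

Step 6
Reactants: 7 (3S,4S)-3,7-dimethylocta-1,6-dien-4-ol
Product: 9 (3S,4S)-3,7-dimethyloct-6-ene-1,4-diol, via bis(9-BBN) adduct 8 (not isolated)
Conditions: 9-BBN (2.2 equiv), THF, 0 °C → rt; then NaOH, H2O2
Reagents that add atoms: hydrogen peroxide, OO
Why: Hydroboration–oxidation with 9-BBN is anti-Markovnikov and far faster at the monosubstituted vinyl group than at the trisubstituted alkene, and no stereocenter is formed or disturbed.

Step 7
Reactants: 9 (3S,4S)-3,7-dimethyloct-6-ene-1,4-diol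
Product: 11 (4S,5S)-4-methyl-5-(3-methylbut-2-en-1-yl)oxolan-2-one, via lactol 10 (not isolated)
Conditions: TEMPO (cat.), PhI(OAc)2, CH2Cl2, rt
Reagents that add atoms: none
Why: Oxoammonium (TEMPO) oxidation takes the primary alcohol to the aldehyde, which closes to the lactol on the C4 hydroxyl and is oxidised on to the cis-4,5-disubstituted γ-lactone with the stereocenters of 9 unchanged.

Step 8
Reactants: 11 (4S,5S)-4-methyl-5-(3-methylbut-2-en-1-yl)oxolan-2-one; 4 [(4R,5S)-2,2-dimethyl-5-vinyl-1,3-dioxolan-4-yl]methyl trifluoromethanesulfonate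
Product: 13 (3S,4S,5S)-3-{[(4R,5S)-2,2-dimethyl-5-vinyl-1,3-dioxolan-4-yl]methyl}-4-methyl-5-(3-methylbut-2-en-1-yl)oxolan-2-one, via lithium enolate 12 (not isolated)
Conditions: LiN(i-Pr)2, THF, −78 °C; then 4, (Me2N)3PO, −78 → −40 °C
Reagents that add atoms: none
Why: SN2 alkylation of the lactone lithium enolate by the primary triflate should occur on the face opposite to the cis-disposed C4 methyl and C5 prenyl groups, which sets C3 as S (3,4-trans).

Step 9
Reactants: 13 (3S,4S,5S)-3-{[(4R,5S)-2,2-dimethyl-5-vinyl-1,3-dioxolan-4-yl]methyl}-4-methyl-5-(3-methylbut-2-en-1-yl)oxolan-2-one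
Product: 14 (2S,3S,4S)-2-{[(4R,5S)-2,2-dimethyl-5-vinyl-1,3-dioxolan-4-yl]methyl}-4-hydroxy-N-methoxy-N,3,7-trimethyloct-6-enamide
Conditions: MeNH(OMe)·HCl, i-PrMgCl, THF, −20 → 0 °C
Reagents that add atoms: N,O-dimethylhydroxylamine hydrochloride, CNOC.Cl
Why: Aminolysis of the lactone by the chloromagnesium amide (Weinreb amide formation) opens the ring to the γ-hydroxy amide under conditions that should not enolise the α-stereocenter.

Step 10
Reactants: 14 (2S,3S,4S)-2-{[(4R,5S)-2,2-dimethyl-5-vinyl-1,3-dioxolan-4-yl]methyl}-4-hydroxy-N-methoxy-N,3,7-trimethyloct-6-enamide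
Product: 15 (2S,3S,4S)-2-{[(4R,5S)-2,2-dimethyl-5-vinyl-1,3-dioxolan-4-yl]methyl}-N-methoxy-N,3,7-trimethyl-4-(TIPS-oxy)oct-6-enamide
Conditions: i-Pr3SiOTf, 2,6-lutidine, CH2Cl2, −78 → 0 °C
Reagents that add atoms: triisopropylsilyl trifluoromethanesulfonate, CC(C)[Si](OS(=O)(=O)C(F)(F)F)(C(C)C)C(C)C
Why: Silylation with the silyl triflate caps the hindered secondary alcohol before it can re-lactonise and gives an ether that should survive the later acid, base and organometallic steps.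

Step 11
Reactants: 15 (2S,3S,4S)-2-{[(4R,5S)-2,2-dimethyl-5-vinyl-1,3-dioxolan-4-yl]methyl}-N-methoxy-N,3,7-trimethyl-4-(TIPS-oxy)oct-6-enamide
Product: 16 (4S,5S,6S)-4-{[(4R,5S)-2,2-dimethyl-5-vinyl-1,3-dioxolan-4-yl]methyl}-5,9-dimethyl-6-(TIPS-oxy)deca-1,8-dien-3-one
Conditions: CH2=CHMgBr, THF, 0 °C; inverse quench into cold aq. HCl
Reagents that add atoms: vinylmagnesium bromide, C=C[Mg]Br
Why: In the Weinreb ketone synthesis the magnesium chelate of the tetrahedral adduct prevents over-addition, and the inverse acidic quench keeps the released amine from adding to the vinyl ketone and leaves C4 unepimerised.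

Step 12
Reactants: 16 (4S,5S,6S)-4-{[(4R,5S)-2,2-dimethyl-5-vinyl-1,3-dioxolan-4-yl]methyl}-5,9-dimethyl-6-(TIPS-oxy)deca-1,8-dien-3-one
Product: 17 (3aS,7S,8aR)-2,2-dimethyl-7-R*-3a,7,8,8a-tetrahydro-6H-cyclohepta[d][1,3]dioxol-6-one
Conditions: second-generation Hoveyda–Grubbs catalyst (5 mol %), CH2Cl2 (2 mM), 40 °C
Reagents that add atoms: none
Why: Ring-closing metathesis should start at the vinyl group next to the dioxolane and close onto the vinyl ketone to give the seven-membered enone, the trisubstituted side-chain alkene being a much poorer partner, and no stereocenter is formed.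

Step 13
Reactants: 17 (3aS,7S,8aR)-2,2-dimethyl-7-R*-3a,7,8,8a-tetrahydro-6H-cyclohepta[d][1,3]dioxol-6-one
Product: 18 (3aS,6S,7S,8aR)-2,2-dimethyl-7-R*-3a,7,8,8a-tetrahydro-6H-cyclohepta[d][1,3]dioxol-6-ol
Conditions: 1-methyl-3,3-diphenyltetrahydro-1H,3H-pyrrolo[1,2-c][1,3,2]oxazaborole (20 mol %, the enantiomer that delivers the 6S alcohol), catecholborane, toluene, −78 °C
Reagents that add atoms: none
Why: In the Corey–Bakshi–Shibata 1,2-reduction the chosen oxazaborolidine enantiomer should place the conjugated alkene flank in the large-group position and deliver hydride to the carbonyl face anti to the C7 side chain (the sense that substrate control is also expected to favour), which sets C6 as S with the hydroxyl cis to the side chain.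

Step 14
Reactants: 18 (3aS,6S,7S,8aR)-2,2-dimethyl-7-R*-3a,7,8,8a-tetrahydro-6H-cyclohepta[d][1,3]dioxol-6-ol
Product: 19 (3aS,6S,7S,8aR)-6-(PMB-oxy)-2,2-dimethyl-7-R*-3a,7,8,8a-tetrahydro-6H-cyclohepta[d][1,3]dioxole
Conditions: NaH, 4-methoxybenzyl chloride, Bu4NI (cat.), THF/DMF, 0 °C → rt
Reagents that add atoms: 4-methoxybenzyl chloride, COc1ccc(CCl)cc1
Why: Williamson etherification gives an ether that is orthogonal to the silyl ethers and to the later acetates, so that this hydroxyl alone can be freed at the end.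

Step 15
Reactants: 19 (3aS,6S,7S,8aR)-6-(PMB-oxy)-2,2-dimethyl-7-R*-3a,7,8,8a-tetrahydro-6H-cyclohepta[d][1,3]dioxole
Product: 20 (1R,2S,5S,6S)-5-(PMB-oxy)-6-R*-cyclohept-3-ene-1,2-diol
Conditions: camphorsulfonic acid (cat.), MeOH, 0 °C → rt
Reagents that add atoms: none
Why: Acid-catalysed transketalisation to methanol removes the isopropylidene group, while the TIPS and PMB ethers are expected to withstand the mild acid.

Step 16
Reactants: 20 (1R,2S,5S,6S)-5-(PMB-oxy)-6-R*-cyclohept-3-ene-1,2-diol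
Product: 21 (4S,5S,7R)-7-hydroxy-4-(PMB-oxy)-5-R*-cyclohept-2-en-1-one
Conditions: MnO2 (activated, excess), CH2Cl2, rt
Reagents that add atoms: none
Why: MnO2 oxidises only the allylic hydroxyl of the diol, which completes the 1,3-transposition of the enone and leaves the neighbouring secondary alcohol free for separate protection.

Step 17
Reactants: 21 (4S,5S,7R)-7-hydroxy-4-(PMB-oxy)-5-R*-cyclohept-2-en-1-one
Product: 22 (4S,5S,7R)-7-(TBS-oxy)-4-(PMB-oxy)-5-R*-cyclohept-2-en-1-one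
Conditions: t-BuMe2SiOTf, 2,6-lutidine, CH2Cl2, −78 °C
Reagents that add atoms: tert-butyldimethylsilyl trifluoromethanesulfonate, CC(C)(C)[Si](C)(C)OS(=O)(=O)C(F)(F)F
Why: Low-temperature silylation of the α-hydroxy ketone gives an α′-silyloxy enone that a cuprate does not cleave reductively, without enolising C7.

Step 18
Reactants: 22 (4S,5S,7R)-7-(TBS-oxy)-4-(PMB-oxy)-5-R*-cyclohept-2-en-1-one
Product: 24 (2R,3S,4R,5S,7R)-2-allyl-7-(TBS-oxy)-4-(PMB-oxy)-3-(prop-1-en-2-yl)-5-R*-cycloheptan-1-one, via lithium enolate 23 (not isolated)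
Conditions: CH2=C(CH3)Li (2.2 equiv), CuI (1.1 equiv), THF, −78 °C; then (Me2N)3PO, allyl iodide, −78 → −30 °C
Reagents that add atoms: prop-1-en-2-yllithium, [Li]C(C)=C; allyl iodide, C=CCI
Why: In this conjugate addition–enolate alkylation (three-component coupling) the cuprate should add to C3 anti to the C4 PMB-oxy group and the C5 side chain, which lie on the same face (C3 becomes S), and allyl iodide should then enter C2 of the regiodefined enolate anti to the new isopropenyl group (C2 becomes R, 2,3-trans).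

Step 19
Reactants: 24 (2R,3S,4R,5S,7R)-2-allyl-7-(TBS-oxy)-4-(PMB-oxy)-3-(prop-1-en-2-yl)-5-R*-cycloheptan-1-one
Product: 25 (3aS,4R,5S,7R,8aR)-7-(TBS-oxy)-4-(PMB-oxy)-3-methyl-5-R*-3a,4,5,6,7,8a-hexahydroazulen-8(1H)-one
Conditions: second-generation Grubbs catalyst (5 mol %), CH2Cl2 (5 mM), 40 °C
Reagents that add atoms: none
Why: Ring-closing olefin metathesis by the Chauvin mechanism: the ruthenium alkylidene forms at the monosubstituted allyl terminus on C2, adds to the 1,1-disubstituted isopropenyl group on C3 through a metallacyclobutane and releases ethylene. The closest known reaction type is ring-closing metathesis of a 1,6-diene to a trisubstituted cyclopentene on a carbocyclic ketone. The cyclopentene closes as a five-membered ring whose new C2=C3 bond joins the former isopropenyl carbon (with its methyl) to the former internal allyl carbon, and loss of ethylene makes the closure irreversible. No stereocenter is created: the trans ring fusion (C3a-H/C8a-H) is inherited from the trans-2,3 arrangement set in step 18, and the neutral conditions leave the α-center C8a untouched. The selectivity needed is chemoselectivity over the trisubstituted side-chain alkene, and it is secured by initiation at the only monosubstituted alkene and by the kinetic advantage of five-ring closure over a ten-membered ring or cross-metathesis. The C8 ketone that made steps 18 and 19 possible stays as the handle for the methylidene group.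

Step 20
Reactants: 25 (3aS,4R,5S,7R,8aR)-7-(TBS-oxy)-4-(PMB-oxy)-3-methyl-5-R*-3a,4,5,6,7,8a-hexahydroazulen-8(1H)-one
Product: 26 (3aS,4R,5S,7R,8aR)-7-(TBS-oxy)-4-(PMB-oxy)-3-methyl-8-methylidene-5-R*-1,3a,4,5,6,7,8,8a-octahydroazulene
Conditions: Zn, CH2Br2, TiCl4 (pre-aged reagent), THF/CH2Cl2, 0 °C → rt
Reagents that add atoms: dibromomethane, BrCBr
Why: Takai–Lombardo methylenation with the non-basic zinc/titanium methylene reagent should olefinate the hindered, enolisable ketone without epimerising C8a or C7.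

Step 21
Reactants: 26 (3aS,4R,5S,7R,8aR)-7-(TBS-oxy)-4-(PMB-oxy)-3-methyl-8-methylidene-5-R*-1,3a,4,5,6,7,8,8a-octahydroazulene
Product: 27 (3aS,4R,5S,7R,8aR)-5-[(2S,3S)-3-hydroxy-6-methylhept-5-en-2-yl]-4-(PMB-oxy)-3-methyl-8-methylidene-1,3a,4,5,6,7,8,8a-octahydroazulen-7-ol
Conditions: Bu4NF, THF, rt → 45 °C
Reagents that add atoms: none
Why: Fluoride-induced desilylation removes both silyl ethers (Si–F bond formation) and leaves the PMB ether and the three alkenes intact.

Step 22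
Reactants: 27 (3aS,4R,5S,7R,8aR)-5-[(2S,3S)-3-hydroxy-6-methylhept-5-en-2-yl]-4-(PMB-oxy)-3-methyl-8-methylidene-1,3a,4,5,6,7,8,8a-octahydroazulen-7-ol
Product: 28 (3aS,4R,5S,7R,8aR)-5-[(2S,3S)-3-acetoxy-6-methylhept-5-en-2-yl]-4-(PMB-oxy)-3-methyl-8-methylidene-1,3a,4,5,6,7,8,8a-octahydroazulen-7-yl acetate
Conditions: Ac2O, Et3N, DMAP (cat.), CH2Cl2, 0 °C → rt
Reagents that add atoms: acetic anhydride, CC(=O)OC(C)=O
Why: DMAP-catalysed acylation esterifies the two free secondary alcohols with retention, the C4 oxygen being masked as the PMB ether.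

Step 23
Reactants: 28 (3aS,4R,5S,7R,8aR)-5-[(2S,3S)-3-acetoxy-6-methylhept-5-en-2-yl]-4-(PMB-oxy)-3-methyl-8-methylidene-1,3a,4,5,6,7,8,8a-octahydroazulen-7-yl acetate
Product: 29 (3aS,4R,5S,7R,8aR)-5-[(2S,3S)-3-acetoxy-6-methylhept-5-en-2-yl]-4-hydroxy-3-methyl-8-methylidene-1,3a,4,5,6,7,8,8a-octahydroazulen-7-yl acetate (target)
Conditions: DDQ, CH2Cl2/pH 7 buffer, 0 °C
Reagents that add atoms: none
Why: Oxidative cleavage of the electron-rich benzyl ether by DDQ (hydride abstraction, then hydrolysis of the oxocarbenium ion) frees the C4 hydroxyl under neutral conditions that spare the acetates and alkenes.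

**Compound list**

1 | (3aR,6aR)-2,2-dimethyldihydrofuro[3,4-d][1,3]dioxol-4(3aH)-one | CC1(C)O[C@H]2C(=O)OC[C@H]2O1 | starting material
2 | (3aR,6aR)-2,2-dimethyltetrahydrofuro[3,4-d][1,3]dioxol-4-ol (anomers) | CC1(C)O[C@H]2C(O)OC[C@H]2O1 | intermediate
3 | [(4R,5S)-2,2-dimethyl-5-vinyl-1,3-dioxolan-4-yl]methanol | CC1(C)O[C@@H](C=C)[C@H](O1)CO | intermediate
4 | [(4R,5S)-2,2-dimethyl-5-vinyl-1,3-dioxolan-4-yl]methyl trifluoromethanesulfonate | CC1(C)O[C@@H](C=C)[C@H](O1)COS(=O)(=O)C(F)(F)F | intermediate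
5 | 4-methylpent-3-en-1-ol | CC(C)=CCCO | starting material
6 | 4-methylpent-3-enal | CC(C)=CCC=O | intermediate
7 | (3S,4S)-3,7-dimethylocta-1,6-dien-4-ol | C=C[C@H](C)[C@H](CC=C(C)C)O | intermediate
8 | 9-[(3S,4S)-4-(9-borabicyclo[3.3.1]nonan-9-yloxy)-3,7-dimethyloct-6-en-1-yl]-9-borabicyclo[3.3.1]nonane (bis(9-BBN) adduct) | C(C[C@H](C)[C@H](CC=C(C)C)OB1C2CCCC1CCC2)B1C2CCCC1CCC2 | intermediate
9 | (3S,4S)-3,7-dimethyloct-6-ene-1,4-diol | OCC[C@H](C)[C@H](CC=C(C)C)O | intermediate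
10 | (4S,5S)-4-methyl-5-(3-methylbut-2-en-1-yl)oxolan-2-ol (lactol) | OC1C[C@H](C)[C@H](CC=C(C)C)O1 | intermediate
11 | (4S,5S)-4-methyl-5-(3-methylbut-2-en-1-yl)oxolan-2-one | O=C1C[C@H](C)[C@H](CC=C(C)C)O1 | intermediate
12 | lithium enolate of 11 | [Li+].[O-]C1=C[C@H](C)[C@H](CC=C(C)C)O1 | intermediate
13 | (3S,4S,5S)-3-{[(4R,5S)-2,2-dimethyl-5-vinyl-1,3-dioxolan-4-yl]methyl}-4-methyl-5-(3-methylbut-2-en-1-yl)oxolan-2-one | CC1(C)O[C@@H](C=C)[C@H](O1)C[C@H]2[C@H](C)[C@H](CC=C(C)C)OC2=O | intermediate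
14 | (2S,3S,4S)-2-{[(4R,5S)-2,2-dimethyl-5-vinyl-1,3-dioxolan-4-yl]methyl}-4-hydroxy-N-methoxy-N,3,7-trimethyloct-6-enamide | CC1(C)O[C@@H](C=C)[C@H](O1)C[C@@H]([C@H](C)[C@H](CC=C(C)C)O)C(=O)N(C)OC | intermediate
15 | (2S,3S,4S)-2-{[(4R,5S)-2,2-dimethyl-5-vinyl-1,3-dioxolan-4-yl]methyl}-N-methoxy-N,3,7-trimethyl-4-(TIPS-oxy)oct-6-enamide | CC1(C)O[C@@H](C=C)[C@H](O1)C[C@@H]([C@H](C)[C@H](CC=C(C)C)O[Si](C(C)C)(C(C)C)C(C)C)C(=O)N(C)OC | intermediate
16 | (4S,5S,6S)-4-{[(4R,5S)-2,2-dimethyl-5-vinyl-1,3-dioxolan-4-yl]methyl}-5,9-dimethyl-6-(TIPS-oxy)deca-1,8-dien-3-one | CC1(C)O[C@@H](C=C)[C@H](O1)C[C@@H]([C@H](C)[C@H](CC=C(C)C)O[Si](C(C)C)(C(C)C)C(C)C)C(=O)C=C | intermediate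
17 | (3aS,7S,8aR)-2,2-dimethyl-7-R*-3a,7,8,8a-tetrahydro-6H-cyclohepta[d][1,3]dioxol-6-one | CC1(C)O[C@@H]2[C@H](O1)C[C@@H]([C@H](C)[C@H](CC=C(C)C)O[Si](C(C)C)(C(C)C)C(C)C)C(=O)C=C2 | intermediate
18 | (3aS,6S,7S,8aR)-2,2-dimethyl-7-R*-3a,7,8,8a-tetrahydro-6H-cyclohepta[d][1,3]dioxol-6-ol | CC1(C)O[C@@H]2[C@H](O1)C[C@@H]([C@H](C)[C@H](CC=C(C)C)O[Si](C(C)C)(C(C)C)C(C)C)[C@@H](O)C=C2 | intermediate
19 | (3aS,6S,7S,8aR)-6-(PMB-oxy)-2,2-dimethyl-7-R*-3a,7,8,8a-tetrahydro-6H-cyclohepta[d][1,3]dioxole | CC1(C)O[C@@H]2[C@H](O1)C[C@@H]([C@H](C)[C@H](CC=C(C)C)O[Si](C(C)C)(C(C)C)C(C)C)[C@@H](OCc1ccc(OC)cc1)C=C2 | intermediate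
20 | (1R,2S,5S,6S)-5-(PMB-oxy)-6-R*-cyclohept-3-ene-1,2-diol | O[C@@H]1[C@H](O)C[C@@H]([C@H](C)[C@H](CC=C(C)C)O[Si](C(C)C)(C(C)C)C(C)C)[C@@H](OCc2ccc(OC)cc2)C=C1 | intermediate
21 | (4S,5S,7R)-7-hydroxy-4-(PMB-oxy)-5-R*-cyclohept-2-en-1-one | O=C1[C@H](O)C[C@@H]([C@H](C)[C@H](CC=C(C)C)O[Si](C(C)C)(C(C)C)C(C)C)[C@@H](OCc2ccc(OC)cc2)C=C1 | intermediate
22 | (4S,5S,7R)-7-(TBS-oxy)-4-(PMB-oxy)-5-R*-cyclohept-2-en-1-one | O=C1[C@H](O[Si](C)(C)C(C)(C)C)C[C@@H]([C@H](C)[C@H](CC=C(C)C)O[Si](C(C)C)(C(C)C)C(C)C)[C@@H](OCc2ccc(OC)cc2)C=C1 | intermediate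
23 | lithium enolate from cuprate addition to 22 (C1–O–Li, C1=C2, isopropenyl at C3) | [Li+].[O-]C=1[C@H](O[Si](C)(C)C(C)(C)C)C[C@@H]([C@H](C)[C@H](CC=C(C)C)O[Si](C(C)C)(C(C)C)C(C)C)[C@@H](OCc2ccc(OC)cc2)[C@H](C(C)=C)C=1 | intermediate
24 | (2R,3S,4R,5S,7R)-2-allyl-7-(TBS-oxy)-4-(PMB-oxy)-3-(prop-1-en-2-yl)-5-R*-cycloheptan-1-one | O=C1[C@H](O[Si](C)(C)C(C)(C)C)C[C@@H]([C@H](C)[C@H](CC=C(C)C)O[Si](C(C)C)(C(C)C)C(C)C)[C@@H](OCc2ccc(OC)cc2)[C@H](C(C)=C)[C@H]1CC=C | intermediate
25 | (3aS,4R,5S,7R,8aR)-7-(TBS-oxy)-4-(PMB-oxy)-3-methyl-5-R*-3a,4,5,6,7,8a-hexahydroazulen-8(1H)-one | O=C1[C@H](O[Si](C)(C)C(C)(C)C)C[C@@H]([C@H](C)[C@H](CC=C(C)C)O[Si](C(C)C)(C(C)C)C(C)C)[C@@H](OCc3ccc(OC)cc3)[C@@H]2C(C)=CC[C@@H]12 | intermediate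
26 | (3aS,4R,5S,7R,8aR)-7-(TBS-oxy)-4-(PMB-oxy)-3-methyl-8-methylidene-5-R*-1,3a,4,5,6,7,8,8a-octahydroazulene | C=C1[C@H](O[Si](C)(C)C(C)(C)C)C[C@@H]([C@H](C)[C@H](CC=C(C)C)O[Si](C(C)C)(C(C)C)C(C)C)[C@@H](OCc3ccc(OC)cc3)[C@@H]2C(C)=CC[C@@H]12 | intermediate
27 | (3aS,4R,5S,7R,8aR)-5-[(2S,3S)-3-hydroxy-6-methylhept-5-en-2-yl]-4-(PMB-oxy)-3-methyl-8-methylidene-1,3a,4,5,6,7,8,8a-octahydroazulen-7-ol | C=C1[C@H](O)C[C@@H]([C@H](C)[C@H](CC=C(C)C)O)[C@@H](OCc3ccc(OC)cc3)[C@@H]2C(C)=CC[C@@H]12 | intermediate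
28 | (3aS,4R,5S,7R,8aR)-5-[(2S,3S)-3-acetoxy-6-methylhept-5-en-2-yl]-4-(PMB-oxy)-3-methyl-8-methylidene-1,3a,4,5,6,7,8,8a-octahydroazulen-7-yl acetate | C=C1[C@H](OC(C)=O)C[C@@H]([C@H](C)[C@H](CC=C(C)C)OC(C)=O)[C@@H](OCc3ccc(OC)cc3)[C@@H]2C(C)=CC[C@@H]12 | intermediate
29 | (3aS,4R,5S,7R,8aR)-5-[(2S,3S)-3-acetoxy-6-methylhept-5-en-2-yl]-4-hydroxy-3-methyl-8-methylidene-1,3a,4,5,6,7,8,8a-octahydroazulen-7-yl acetate | C=C1[C@H](OC(C)=O)C[C@@H]([C@H](C)[C@H](CC=C(C)C)OC(C)=O)[C@@H](O)[C@@H]2C(C)=CC[C@@H]12 | target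

**Step count and risks**

Total step count: 23 (3 steps to triflate 4, 20 steps in the main line). Longest linear sequence: 20 steps (steps 4–23, from 4-methylpent-3-en-1-ol 5).

Steps most likely to fail:

Step 18. The cuprate-derived enolate may alkylate sluggishly, so that proton exchange with the product, loss of regiocontrol and double allylation compete. The fallback sets out from 22 and comes back at 24: the same cuprate addition is quenched on oxygen with allyl chloroformate to give the allyl enol carbonate F1. Pd(PPh3)4 (zerovalent palladium) in THF then brings about the decarboxylative Tsuji allylation, in which the π-allylpalladium cation and the regiodefined enolate should recombine at C2 anti to the isopropenyl group to give 24.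

Step 13. Facial selectivity may be poor if catalyst control and substrate bias oppose each other, and 1,4-reduction may compete. The fallback sets out from 15 and comes back at 19, creating the carbinol centre before the ring instead of after it. LiC≡CSiMe3 converts 15 into the ynone F2. Noyori transfer hydrogenation with RuCl(p-cymene)[(R,R)-TsDPEN] in i-PrOH should give the (3R) propargylic alcohol F3 under reagent control. K2CO3 in MeOH removes the silyl group to give the terminal alkyne F4, and NaH with 4-methoxybenzyl chloride gives the PMB ether F5. Semihydrogenation over Pd/CaCO3 poisoned with Pb(OAc)2 and quinoline gives the diene F6, and ring-closing metathesis with the second-generation Grubbs catalyst closes the seven-membered ring to 19.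

Step 8. SN2 displacement at the β-oxygenated primary carbon may be slow, so that decomposition of the triflate and proton transfer from unreacted lactone take over. The fallback sets out from 3 and 11 and comes back at 13, replacing the alkylation by an aldol addition and a radical deoxygenation. Dess–Martin oxidation of 3 gives the aldehyde F7. Addition of enolate 12 to F7 at −78 °C gives the β-hydroxy lactone F8, again anti to the C4 methyl. 1,1′-Thiocarbonyldiimidazole converts it into the imidazolylthiocarbonyl ester F9, and Bu3SnH with AIBN in toluene at 80 °C (Barton–McCombie deoxygenation) removes the oxygen to give 13.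

**Further compounds**

F1 | step 18 | allyl (3S,4R,5S,7R)-7-(TBS-oxy)-4-(PMB-oxy)-3-(prop-1-en-2-yl)-5-R*-cyclohept-1-en-1-yl carbonate | C=CCOC(=O)OC=1[C@H](O[Si](C)(C)C(C)(C)C)C[C@@H]([C@H](C)[C@H](CC=C(C)C)O[Si](C(C)C)(C(C)C)C(C)C)[C@@H](OCc2ccc(OC)cc2)[C@H](C(C)=C)C=1
F2 | step 13 | (4S,5S,6S)-4-{[(4R,5S)-2,2-dimethyl-5-vinyl-1,3-dioxolan-4-yl]methyl}-5,9-dimethyl-6-(TIPS-oxy)-1-(trimethylsilyl)dec-8-en-1-yn-3-one | CC1(C)O[C@@H](C=C)[C@H](O1)C[C@@H]([C@H](C)[C@H](CC=C(C)C)O[Si](C(C)C)(C(C)C)C(C)C)C(=O)C#C[Si](C)(C)C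
F3 | step 13 | (3R,4S,5S,6S)-4-{[(4R,5S)-2,2-dimethyl-5-vinyl-1,3-dioxolan-4-yl]methyl}-5,9-dimethyl-6-(TIPS-oxy)-1-(trimethylsilyl)dec-8-en-1-yn-3-ol | CC1(C)O[C@@H](C=C)[C@H](O1)C[C@@H]([C@H](C)[C@H](CC=C(C)C)O[Si](C(C)C)(C(C)C)C(C)C)[C@@H](O)C#C[Si](C)(C)C
F4 | step 13 | (3R,4S,5S,6S)-4-{[(4R,5S)-2,2-dimethyl-5-vinyl-1,3-dioxolan-4-yl]methyl}-5,9-dimethyl-6-(TIPS-oxy)dec-8-en-1-yn-3-ol | CC1(C)O[C@@H](C=C)[C@H](O1)C[C@@H]([C@H](C)[C@H](CC=C(C)C)O[Si](C(C)C)(C(C)C)C(C)C)[C@@H](O)C#C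
F5 | step 13 | PMB ether of F4 (3-(PMB-oxy) terminal alkyne) | CC1(C)O[C@@H](C=C)[C@H](O1)C[C@@H]([C@H](C)[C@H](CC=C(C)C)O[Si](C(C)C)(C(C)C)C(C)C)[C@@H](OCc1ccc(OC)cc1)C#C
F6 | step 13 | 3-(PMB-oxy)-4-{[(4R,5S)-2,2-dimethyl-5-vinyl-1,3-dioxolan-4-yl]methyl}-5,9-dimethyl-6-(TIPS-oxy)deca-1,8-diene (configuration as in F5) | CC1(C)O[C@@H](C=C)[C@H](O1)C[C@@H]([C@H](C)[C@H](CC=C(C)C)O[Si](C(C)C)(C(C)C)C(C)C)[C@@H](OCc1ccc(OC)cc1)C=C
F7 | step 8 | (4S,5S)-2,2-dimethyl-5-vinyl-1,3-dioxolane-4-carbaldehyde | CC1(C)O[C@@H](C=C)[C@H](O1)C=O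
F8 | step 8 | aldol adduct of 12 and F7 (3-[(dioxolanyl)(hydroxy)methyl] lactone, carbinol epimers) | CC1(C)O[C@@H](C=C)[C@H](O1)C(O)[C@H]1[C@H](C)[C@H](CC=C(C)C)OC1=O
F9 | step 8 | O-(imidazol-1-ylthiocarbonyl) derivative of F8 | CC1(C)O[C@@H](C=C)[C@H](O1)C(OC(=S)n1ccnc1)[C@H]1[C@H](C)[C@H](CC=C(C)C)OC1=O
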